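**Plan** (target numbered as a bicyclo[3.2.1]oct-3-ene-2,8-dione: C1 = bridgehead between the C2 and C8 ketones, C4 = styryl carbon, C5 = second bridgehead, C6 = CH carrying the resorcinol ring, C7 = CH carrying the 4-hydroxyphenyl ring)
1. Cuts, in retrosynthetic order: four O–Si bonds; the aryl–vinyl bond (Heck); the C4–vinyl bond together with the C3=C4 unsaturation; the C1–C7 bond; the C1–C2 bond (Claisen); the C7–aryl bond; the C5–C6 bond (Michael).
2. Forward: the open-chain C5–C6 bond first, then the aryl group on C7, then the six-membered ring C1–C2–C3–C4–C5–C8 as a cyclohexane-1,3-dione, then the five-membered ring C1–C8–C5–C6–C7 by bridging C1 to C7; the C3=C4 alkene, vinyl group, aryl group and free phenols follow.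
3. Feature used: C1 lies between both ketones (it is the 2-carbon of a cyclohexane-1,3-dione once C1–C7 is cut) and C7 is benzylic to a para-oxygenated ring (a latent benzylic cation or para-quinone methide) held two atoms from C5; joining them bridges the dione.
4. Helpers: a nitro group on C7 activates the Michael acceptor, then carries the arylation, then leaves. The ring stays dihydro at C3–C4 until it is bridged, because the unbridged C3=C4 enedione is only a resorcinol tautomer and a styryl alkene on C4 would trap the C7 cation.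
5. Stereochemistry: C5 and C6 come from one catalytic enantioselective anti-Michael addition; C1 and C7 are relayed from them in the key step; the E alkene comes from the Heck reaction.

Key step: step 6

Abbreviations: TIPS = triisopropylsilyl, TIPSO = (triisopropylsilyl)oxy, TBS = tert-butyldimethylsilyl, TMS = trimethylsilyl, IBX = 2-iodoxybenzoic acid.
Assumption: the antipode of the primary amine–thiourea catalyst in step 3 is the one that gives the (4R,5R) adduct; the anti relative configuration is the intrinsic preference of this catalyst class with open-chain ketones.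
Assumption: 7 and 16 are purchased as such (silyl ethers of 4-bromophenol and 4-iodophenol).

Step 1
Reactants: 1 3,5-dihydroxybenzaldehyde
Product: 2 3,5-bis(TIPSO)benzaldehyde
Conditions: TIPSCl (2.4 equiv), imidazole (5 equiv), DMF, rt
Reagents that add atoms: triisopropylsilyl chloride, CC(C)[Si](Cl)(C(C)C)C(C)C
Why: Silylation of both phenols gives aryl TIPS ethers that tolerate the later carbonate, amide-base, Lewis-acid and organometallic steps and are removed by fluoride at the end.

Step 2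
Reactants: 2 3,5-bis(TIPSO)benzaldehyde; 3 nitromethane
Product: 4 (E)-1-(2-nitroethenyl)-3,5-bis(TIPSO)benzene
Conditions: CH3NO2 (solvent), NH4OAc (0.3 equiv), 90 °C
Reagents that add atoms: none
Why: Henry (nitroaldol) condensation with dehydration should give the thermodynamically favoured E nitroalkene.

Step 3
Reactants: 4 (E)-1-(2-nitroethenyl)-3,5-bis(TIPSO)benzene; 5 ethyl 5-oxohexanoate
Product: 6 ethyl (4R,5R)-4-acetyl-5-[3,5-bis(TIPSO)phenyl]-6-nitrohexanoate
Conditions: 5 (5 equiv), chiral primary amine–thiourea catalyst (N-(trans-2-aminocyclohexyl)thiourea of a tert-leucine amide, 10 mol%), PhCO2H (5 mol%), toluene, rt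
Reagents that add atoms: none
Why: Asymmetric enamine Michael addition in which the more substituted Z-enamine of the methyl ketone adds to the thiourea-bound nitroalkene to give the anti adduct, so that both stereocentres (future C5 and C6) are set under catalyst control.

Step 4
Reactants: 6 ethyl (4R,5R)-4-acetyl-5-[3,5-bis(TIPSO)phenyl]-6-nitrohexanoate; 7 (4-bromophenoxy)triisopropylsilane
Product: 8 ethyl (4R,5R,6RS)-4-acetyl-5-[3,5-bis(TIPSO)phenyl]-6-nitro-6-[4-(TIPSO)phenyl]hexanoate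
Conditions: Pd2(dba)3 (2.5 mol%), 2-(di-tert-butylphosphino)-2'-methylbiphenyl (6 mol%), Cs2CO3 (1.2 equiv), DME, 50 °C; aq. NH4Cl
Reagents that add atoms: none
Why: Palladium-catalysed α-arylation of a nitroalkane, in which the caesium nitronate (far more acidic than the ketone or ester α-positions) couples with the arylpalladium bromide; the new centre (future C7) is left as a mixture because it is planarised in step 6.

Step 5
Reactants: 8 ethyl (4R,5R,6RS)-4-acetyl-5-[3,5-bis(TIPSO)phenyl]-6-nitro-6-[4-(TIPSO)phenyl]hexanoate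
Product: 9 (4R)-4-{(1R,2RS)-1-[3,5-bis(TIPSO)phenyl]-2-nitro-2-[4-(TIPSO)phenyl]ethyl}cyclohexane-1,3-dione
Conditions: LiN(SiMe3)2 (3.3 equiv), THF, −78 → 0 °C; then 1 M HCl to pH 3–4, 0 °C
Reagents that add atoms: none
Why: Intramolecular Claisen condensation, in which kinetic deprotonation of the methyl ketone (the nitronate forms first and is inert) and attack on the ethyl ester close the six-membered ring, the product sitting as its dione enolate so that the stereocentre next to the ring ketone is not epimerised.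

Step 6
Reactants: 9 (4R)-4-{(1R,2RS)-1-[3,5-bis(TIPSO)phenyl]-2-nitro-2-[4-(TIPSO)phenyl]ethyl}cyclohexane-1,3-dione
Product: 10 (1R,5R,6R,7R)-6-[3,5-bis(TIPSO)phenyl]-7-[4-(TIPSO)phenyl]bicyclo[3.2.1]octane-2,8-dione
Conditions: SnCl4 (2.5 equiv), CH2Cl2 (0.01 M), −78 → 0 °C; aq. NaHCO3
Reagents that add atoms: none
Why: SnCl4 binds the enolised dione as a chlorotin β-diketonate and ionises the secondary benzylic C–NO2 bond to a cation stabilised by the para-silyloxyphenyl ring, onto which the dione carbon C1, held two atoms away through C5 and C6, collapses. The closest known reaction types are the Lewis-acid SN1 replacement of benzylic and tertiary nitro groups by carbon nucleophiles, the Friedel–Crafts-type benzylation of 1,3-diketones, and the cation-to-enol ring closure that ends the known (5+2) route from quinone monoketals and styrenes to bicyclo[3.2.1]octenediones. The five-membered ring C1–C8–C5–C6–C7 closes 5-exo-trig at the cationic carbon and enol-exo with respect to the C1=C2 enol, with the C5–C6 bond axial on the dione ring, and the seven-membered ring C1–C2–C3–C4–C5–C6–C7 follows from this bridging. C1 can bond only on the face that carries the axial C5–C6 bond, so its configuration is fixed by C5; at C7 the aryl group takes the exo position, trans to the C6 aryl group that the step-3 configuration forces endo, because the alternative eclipses both aryl groups under the six-membered ring. The step needs C- over O-alkylation and capture over E1 loss of the C6 proton: an O-adduct at the C8 oxygen is a para-silyloxybenzylic vinylogous ester that re-ionises under SnCl4 while the C–C bond does not, and with C3–C4 still saturated there is no rearomatisation and no styryl alkene to divert the cation.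

Step 7
Reactants: 10 (1R,5R,6R,7R)-6-[3,5-bis(TIPSO)phenyl]-7-[4-(TIPSO)phenyl]bicyclo[3.2.1]octane-2,8-dione
Product: 12 (1R,5R,6R,7R)-6-[3,5-bis(TIPSO)phenyl]-7-[4-(TIPSO)phenyl]bicyclo[3.2.1]oct-3-ene-2,8-dione, via trimethylsilyl enol ether 11 (not isolated)
Conditions: Me3SiOTf, Et3N, CH2Cl2, 0 °C; then IBX, 4-methoxypyridine N-oxide, DMSO, rt
Reagents that add atoms: none
Why: Soft enolisation can occur only towards C3 (C1 is a bridgehead and C8 has no enolisable α-hydrogen), and IBX dehydrogenation of the silyl enol ether installs the C3=C4 bond, which can no longer aromatise the ring because C1 and C5 are now bridgeheads.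

Step 8
Reactants: 12 (1R,5R,6R,7R)-6-[3,5-bis(TIPSO)phenyl]-7-[4-(TIPSO)phenyl]bicyclo[3.2.1]oct-3-ene-2,8-dione; 13 vinylmagnesium bromide
Product: 15 (1R,5S,6R,7R)-4-ethenyl-6-[3,5-bis(TIPSO)phenyl]-7-[4-(TIPSO)phenyl]bicyclo[3.2.1]oct-3-ene-2,8-dione, via trimethylsilyl enol ether 14 (not isolated)
Conditions: 13 (1.5 equiv), CuBr·SMe2 (10 mol%), Me3SiCl, DMPU, THF, −78 °C; then IBX, 4-methoxypyridine N-oxide, DMSO, rt
Reagents that add atoms: none
Why: Copper-catalysed, Me3SiCl-accelerated conjugate addition of the Grignard reagent places the vinyl group on C4 from the face away from the C6–C7 bridge (the other face is covered by the endo aryl group on C6), and IBX dehydrogenation of the trapped silyl enol ether restores the C3=C4 bond and erases the transient C4 stereocentre.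

Step 9
Reactants: 15 (1R,5S,6R,7R)-4-ethenyl-6-[3,5-bis(TIPSO)phenyl]-7-[4-(TIPSO)phenyl]bicyclo[3.2.1]oct-3-ene-2,8-dione; 16 tert-butyl(4-iodophenoxy)dimethylsilane
Product: 17 (1R,5S,6R,7R)-4-{(E)-2-[4-(TBS-oxy)phenyl]ethenyl}-6-[3,5-bis(TIPSO)phenyl]-7-[4-(TIPSO)phenyl]bicyclo[3.2.1]oct-3-ene-2,8-dione
Conditions: Pd(OAc)2 (5 mol%), P(o-tol)3 (10 mol%), Et3N, MeCN, 70 °C
Reagents that add atoms: none
Why: Heck reaction, in which the arylpalladium iodide inserts at the unhindered terminal vinyl carbon and syn β-hydride elimination gives the E styryl diene, the trisubstituted C3=C4 alkene being too hindered to insert.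

Step 10
Reactants: 17 (1R,5S,6R,7R)-4-{(E)-2-[4-(TBS-oxy)phenyl]ethenyl}-6-[3,5-bis(TIPSO)phenyl]-7-[4-(TIPSO)phenyl]bicyclo[3.2.1]oct-3-ene-2,8-dione
Product: 18 (1R,5S,6R,7R)-6-(3,5-dihydroxyphenyl)-7-(4-hydroxyphenyl)-4-[(E)-2-(4-hydroxyphenyl)ethenyl]bicyclo[3.2.1]oct-3-ene-2,8-dione
Conditions: Bu4NF, AcOH (1:1, 6 equiv), THF, 0 °C → rt
Reagents that add atoms: none
Why: Acetic-acid-buffered fluoride cleaves all four aryl silyl ethers without building up free phenoxide or strong acid, either of which could reopen the C1–C7 bond through the para-hydroxyphenyl group.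

**Compound list**
1 | 3,5-dihydroxybenzaldehyde | O=Cc1cc(O)cc(O)c1 | starting material
2 | 3,5-bis[(triisopropylsilyl)oxy]benzaldehyde | O=Cc1cc(O[Si](C(C)C)(C(C)C)C(C)C)cc(O[Si](C(C)C)(C(C)C)C(C)C)c1 | intermediate
3 | nitromethane | C[N+](=O)[O-] | starting material
4 | (E)-1-(2-nitroethenyl)-3,5-bis[(triisopropylsilyl)oxy]benzene | [O-][N+](=O)/C=C/c1cc(O[Si](C(C)C)(C(C)C)C(C)C)cc(O[Si](C(C)C)(C(C)C)C(C)C)c1 | intermediate
5 | ethyl 5-oxohexanoate | CCOC(=O)CCCC(C)=O | starting material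
6 | ethyl (4R,5R)-4-acetyl-5-{3,5-bis[(triisopropylsilyl)oxy]phenyl}-6-nitrohexanoate | CCOC(=O)CC[C@@H](C(C)=O)[C@@H](C[N+](=O)[O-])c1cc(O[Si](C(C)C)(C(C)C)C(C)C)cc(O[Si](C(C)C)(C(C)C)C(C)C)c1 | intermediate
7 | (4-bromophenoxy)triisopropylsilane | Brc1ccc(O[Si](C(C)C)(C(C)C)C(C)C)cc1 | starting material
8 | ethyl (4R,5R,6RS)-4-acetyl-5-{3,5-bis[(triisopropylsilyl)oxy]phenyl}-6-nitro-6-{4-[(triisopropylsilyl)oxy]phenyl}hexanoate | CCOC(=O)CC[C@@H](C(C)=O)[C@@H](C(c1ccc(O[Si](C(C)C)(C(C)C)C(C)C)cc1)[N+](=O)[O-])c1cc(O[Si](C(C)C)(C(C)C)C(C)C)cc(O[Si](C(C)C)(C(C)C)C(C)C)c1 | intermediate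
9 | (4R)-4-[(1R,2RS)-1-{3,5-bis[(triisopropylsilyl)oxy]phenyl}-2-nitro-2-{4-[(triisopropylsilyl)oxy]phenyl}ethyl]cyclohexane-1,3-dione (drawn as the diketo tautomer) | O=C1CC[C@@H](C(=O)C1)[C@@H](C(c1ccc(O[Si](C(C)C)(C(C)C)C(C)C)cc1)[N+](=O)[O-])c1cc(O[Si](C(C)C)(C(C)C)C(C)C)cc(O[Si](C(C)C)(C(C)C)C(C)C)c1 | intermediate
10 | (1R,5R,6R,7R)-6-{3,5-bis[(triisopropylsilyl)oxy]phenyl}-7-{4-[(triisopropylsilyl)oxy]phenyl}bicyclo[3.2.1]octane-2,8-dione (C6 aryl endo, C7 aryl exo) | O=C1CC[C@H]2C(=O)[C@@H]1[C@H](c1ccc(O[Si](C(C)C)(C(C)C)C(C)C)cc1)[C@H]2c1cc(O[Si](C(C)C)(C(C)C)C(C)C)cc(O[Si](C(C)C)(C(C)C)C(C)C)c1 | intermediate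
11 | {[(1R,5R,6R,7R)-6-{3,5-bis[(triisopropylsilyl)oxy]phenyl}-7-{4-[(triisopropylsilyl)oxy]phenyl}-8-oxobicyclo[3.2.1]oct-2-en-2-yl]oxy}trimethylsilane | C[Si](C)(C)OC1=CC[C@H]2C(=O)[C@@H]1[C@H](c1ccc(O[Si](C(C)C)(C(C)C)C(C)C)cc1)[C@H]2c1cc(O[Si](C(C)C)(C(C)C)C(C)C)cc(O[Si](C(C)C)(C(C)C)C(C)C)c1 | intermediate
12 | (1R,5R,6R,7R)-6-{3,5-bis[(triisopropylsilyl)oxy]phenyl}-7-{4-[(triisopropylsilyl)oxy]phenyl}bicyclo[3.2.1]oct-3-ene-2,8-dione | O=C1C=C[C@H]2C(=O)[C@@H]1[C@H](c1ccc(O[Si](C(C)C)(C(C)C)C(C)C)cc1)[C@H]2c1cc(O[Si](C(C)C)(C(C)C)C(C)C)cc(O[Si](C(C)C)(C(C)C)C(C)C)c1 | intermediate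
13 | vinylmagnesium bromide | C=C[Mg]Br | starting material
14 | {[(1R,4R,5R,6R,7R)-4-ethenyl-6-{3,5-bis[(triisopropylsilyl)oxy]phenyl}-7-{4-[(triisopropylsilyl)oxy]phenyl}-8-oxobicyclo[3.2.1]oct-2-en-2-yl]oxy}trimethylsilane (vinyl on the face away from the C6–C7 bridge) | C[Si](C)(C)OC1=C[C@@H](C=C)[C@H]2C(=O)[C@@H]1[C@H](c1ccc(O[Si](C(C)C)(C(C)C)C(C)C)cc1)[C@H]2c1cc(O[Si](C(C)C)(C(C)C)C(C)C)cc(O[Si](C(C)C)(C(C)C)C(C)C)c1 | intermediate
15 | (1R,5S,6R,7R)-4-ethenyl-6-{3,5-bis[(triisopropylsilyl)oxy]phenyl}-7-{4-[(triisopropylsilyl)oxy]phenyl}bicyclo[3.2.1]oct-3-ene-2,8-dione | O=C1C=C(C=C)[C@H]2C(=O)[C@@H]1[C@H](c1ccc(O[Si](C(C)C)(C(C)C)C(C)C)cc1)[C@H]2c1cc(O[Si](C(C)C)(C(C)C)C(C)C)cc(O[Si](C(C)C)(C(C)C)C(C)C)c1 | intermediate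
16 | tert-butyl(4-iodophenoxy)dimethylsilane | Ic1ccc(O[Si](C)(C)C(C)(C)C)cc1 | starting material
17 | (1R,5S,6R,7R)-4-[(E)-2-{4-[(tert-butyldimethylsilyl)oxy]phenyl}ethenyl]-6-{3,5-bis[(triisopropylsilyl)oxy]phenyl}-7-{4-[(triisopropylsilyl)oxy]phenyl}bicyclo[3.2.1]oct-3-ene-2,8-dione | O=C1C=C(/C=C/c2ccc(O[Si](C)(C)C(C)(C)C)cc2)[C@H]2C(=O)[C@@H]1[C@H](c1ccc(O[Si](C(C)C)(C(C)C)C(C)C)cc1)[C@H]2c1cc(O[Si](C(C)C)(C(C)C)C(C)C)cc(O[Si](C(C)C)(C(C)C)C(C)C)c1 | intermediate
18 | (1R,5S,6R,7R)-6-(3,5-dihydroxyphenyl)-7-(4-hydroxyphenyl)-4-[(E)-2-(4-hydroxyphenyl)ethenyl]bicyclo[3.2.1]oct-3-ene-2,8-dione | O=C1C=C(/C=C/c2ccc(O)cc2)[C@H]2C(=O)[C@@H]1[C@H](c1ccc(O)cc1)[C@H]2c1cc(O)cc(O)c1 | target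

Total step count: 10. Longest linear sequence: 10 steps (1 → 18).

**Steps most likely to fail**

Step 6. The benzylic cation may be captured through the C8 enol oxygen instead of C1, may lose the C6 proton (E1, which would also erode the C6 configuration if it reverses), or the nitro group may ionise too slowly. The fallback changes from a cation to a neutral para-quinone methide. Setting out from 9, Bu4NF in THF followed by aqueous NaHCO3 buffer removes the three silyl groups; the phenoxide of the 4-hydroxyphenyl ring then expels nitrite (vinylogous E1cB) and the dione enolate adds 1,6 to the quinone methide. Oxygen adducts revert through the phenoxide while the C–C adduct accumulates, giving the triphenol bicyclic dione F1. Resilylation with TIPSCl and imidazole returns to the route at 10.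

Step 4. The β-branched nitronate may couple slowly with the electron-rich aryl bromide, and prolonged heating with carbonate may epimerise the centre next to the ketone. The fallback makes the C7–aryl bond by carbonyl addition instead of cross-coupling. Setting out from 6, a TiCl3/NH4OAc Nef reaction gives the aldehyde F2, which is used at once and cold because the centre next to the formyl group is epimerisable. The aryl Grignard reagent F3 (from 7 and Mg) adds at −78 °C to the aldehyde only and gives the benzylic alcohol F4. Claisen cyclisation with LiN(SiMe3)2 gives the hydroxy dione F5, and BF3·OEt2 in CH2Cl2 at −40 °C ionises the benzylic alcohol for the same bridging C-alkylation. This replaces steps 5 and 6 and returns to the route at 10.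

Step 8. The Grignard reagent may add 1,2 to the strained C8 ketone, and the second dehydrogenation may be slow because the hydrogen left on C4 lies on the face shielded by the C6–C7 bridge. The fallback uses addition–elimination instead of addition–oxidation. Setting out from 12, conjugate addition of PhSH with Et3N gives the β-phenylthio ketone F6. N-Chlorosuccinimide (Pummerer-type chlorination and elimination) gives the β-(phenylthio)enone F7. Bromomagnesium divinylcuprate (from 13 and CuI) then adds and expels thiophenolate, returning to the route at 15.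

**Further compounds**
F1 | step 6 | (1R,5R,6R,7R)-6-(3,5-dihydroxyphenyl)-7-(4-hydroxyphenyl)bicyclo[3.2.1]octane-2,8-dione | O=C1CC[C@H]2C(=O)[C@@H]1[C@H](c1ccc(O)cc1)[C@H]2c1cc(O)cc(O)c1
F2 | step 4 | ethyl (4R,5R)-4-acetyl-5-{3,5-bis[(triisopropylsilyl)oxy]phenyl}-6-oxohexanoate | CCOC(=O)CC[C@@H](C(C)=O)[C@@H](C=O)c1cc(O[Si](C(C)C)(C(C)C)C(C)C)cc(O[Si](C(C)C)(C(C)C)C(C)C)c1
F3 | step 4 | {4-[(triisopropylsilyl)oxy]phenyl}magnesium bromide | Br[Mg]c1ccc(O[Si](C(C)C)(C(C)C)C(C)C)cc1
F4 | step 4 | ethyl (4R,5R,6RS)-4-acetyl-5-{3,5-bis[(triisopropylsilyl)oxy]phenyl}-6-hydroxy-6-{4-[(triisopropylsilyl)oxy]phenyl}hexanoate | CCOC(=O)CC[C@@H](C(C)=O)[C@@H](C(O)c1ccc(O[Si](C(C)C)(C(C)C)C(C)C)cc1)c1cc(O[Si](C(C)C)(C(C)C)C(C)C)cc(O[Si](C(C)C)(C(C)C)C(C)C)c1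
F5 | step 4 | (4R)-4-[(1R,2RS)-1-{3,5-bis[(triisopropylsilyl)oxy]phenyl}-2-hydroxy-2-{4-[(triisopropylsilyl)oxy]phenyl}ethyl]cyclohexane-1,3-dione | O=C1CC[C@@H](C(=O)C1)[C@@H](C(O)c1ccc(O[Si](C(C)C)(C(C)C)C(C)C)cc1)c1cc(O[Si](C(C)C)(C(C)C)C(C)C)cc(O[Si](C(C)C)(C(C)C)C(C)C)c1
F6 | step 8 | 4-(phenylsulfanyl) derivative of 10 (sulfur on the face away from the C6–C7 bridge) | O=C1C[C@@H](Sc3ccccc3)[C@H]2C(=O)[C@@H]1[C@H](c1ccc(O[Si](C(C)C)(C(C)C)C(C)C)cc1)[C@H]2c1cc(O[Si](C(C)C)(C(C)C)C(C)C)cc(O[Si](C(C)C)(C(C)C)C(C)C)c1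
F7 | step 8 | 4-(phenylsulfanyl) derivative of 12 (β-(phenylthio)enone) | O=C1C=C(Sc3ccccc3)[C@H]2C(=O)[C@@H]1[C@H](c1ccc(O[Si](C(C)C)(C(C)C)C(C)C)cc1)[C@H]2c1cc(O[Si](C(C)C)(C(C)C)C(C)C)cc(O[Si](C(C)C)(C(C)C)C(C)C)c1
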